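**Assumption (one line):** germacrane numbering is used throughout (C1 = THF CH, C4 = THF quaternary C, C5=C6 = ylidene, C7=C11 = butenolide alkene, C8 = ester carbinol, C10 = tertiary carbinol, C12 = lactone C=O, C13 = CH2O). The lactol carbon C6 of 20, 22 and 24 is carried as an epimer mixture because it becomes sp2 in the last step.

## Retrosynthetic overview
1. Target 25 ⇐ lactol 20, by C13 acetylation, then C8 methacrylation combined with dehydration to the 5E-ylidene lactone.
2. 20 ⇐ tetracycle 17. Key ring expansion: alkoxy-radical β-scission of the C1–C6 bond shared by rings A and B (6/6 → ten-membered ring plus THF).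
3. 17 ⇐ 15, by intramolecular furan Diels–Alder reaction (rings A and B formed together) and hydrogenation. Ring C (butenolide) is already in place.
4. 15 ⇐ (Z)-β-iodoenone 13 + CO (ring C, formed first). 13 ⇐ aldehyde 7 + ynone 11 (halo-aldol).
5. 7 ⇐ 2-methylfuran + Ac2O + allyl-MgBr (asymmetric allylboration sets C10). 11 ⇐ propargyl alcohol + N-methoxy-N-methylacetamide.

## Route

Step 1
Reactants: 1 2-methylfuran; 2 acetic anhydride
Product: 3 1-(5-methylfuran-2-yl)ethan-1-one
Conditions: 85% H3PO4 (5 mol %), neat, 0 to 45 °C, 2 h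
Reagents that add atoms: none
Why: Friedel–Crafts acylation of an electron-rich furan takes place only at the free α-position, and no stereocentre is formed.

Step 2
Reactants: 3 1-(5-methylfuran-2-yl)ethan-1-one; 4 allylmagnesium bromide
Product: 6 (R)-2-(5-methylfuran-2-yl)pent-4-en-2-ol, via allyl(diisopropoxy)borane 5 (not isolated)
Conditions: 4, B(OiPr)3, Et2O, −78 °C to rt, filter; then 3, (R)-3,3'-Br2-BINOL (15 mol %; the antipode gives ent-6), PhMe/PhCF3, −35 °C, 15 h; aq. NaHCO3
Reagents that add atoms: triisopropyl borate CC(C)OB(OC(C)C)OC(C)C (its atoms stay only in 5)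
Why: In this BINOL-catalysed asymmetric allylboration of an aryl methyl ketone, ligand exchange gives a chiral allylboronate whose closed chair transition state distinguishes furyl from methyl and sets C10 as R.

Step 3
Reactants: 6 (R)-2-(5-methylfuran-2-yl)pent-4-en-2-ol
Product: 7 (R)-3-hydroxy-3-(5-methylfuran-2-yl)butanal
Conditions: OsO4 (2 mol %), NaIO4 (2.2 equiv), 2,6-lutidine (2 equiv), dioxane/H2O 3:1, 0 °C to rt; used crude
Reagents that add atoms: sodium periodate [Na+].[O-]I(=O)(=O)=O (oxygen, relayed through OsO4)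
Why: In this Lemieux–Johnson cleavage the terminal alkene is dihydroxylated faster than the furan, and the lutidine buffer protects the acid-labile tertiary furfuryl alcohol, so C10 is untouched.

Step 4
Reactants: 8 prop-2-yn-1-ol; 9 N-methoxy-N-methylacetamide
Product: 11 5-hydroxypent-3-yn-2-one, via dilithiated propargyl alcohol 10 (not isolated)
Conditions: n-BuLi (2.1 equiv), THF, −78 °C; then 9, −78 to 0 °C; aq. NH4Cl
Reagents that add atoms: n-butyllithium [Li]CCCC (lithium only in 10)
Why: In this Weinreb ketone synthesis the chelated tetrahedral adduct stops the acetylide addition at the ynone stage.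

Step 5
Reactants: 7 (R)-3-hydroxy-3-(5-methylfuran-2-yl)butanal; 11 5-hydroxypent-3-yn-2-one
Product: 13 (Z)-3-[(1S,3R)-1,3-dihydroxy-3-(5-methylfuran-2-yl)butyl]-5-hydroxy-4-iodopent-3-en-2-one, via magnesium iodoallenolate 12 (not isolated)
Conditions: MgI2 (1.5 equiv), CH2Cl2, −20 to 0 °C; aq. NaHCO3/Na2S2O3
Reagents that add atoms: magnesium iodide [Mg+2].[I-].[I-]
Why: In this halo-aldol (β-iodo Morita–Baylis–Hillman) reaction iodide adds to C11 and the allenolate carbon C7 attacks the aldehyde anti to iodine, which places I cis to the acetyl group (Z); the aldehyde sits in a six-membered Mg chelate with the C10–OH (furyl pseudo-equatorial, methyl pseudo-axial), so attack anti to methyl gives the 1,3-syn diol with C8 = S.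

Step 6
Reactants: 13 (Z)-β-iodoenone triol; 14 carbon monoxide
Product: 15 4-[(1S,3R)-1,3-dihydroxy-3-(5-methylfuran-2-yl)butyl]-3-(hydroxymethyl)-5-methylidenefuran-2(5H)-one
Conditions: CO (20 bar), PdCl2(PPh3)2 (5 mol %), Et3N (2 equiv), MeCN, 60 °C
Reagents that add atoms: none
Why: In this carbonylative lactonisation of a (Z)-β-iodoenone, oxidative addition and CO insertion give an acylpalladium that is cis to the methyl ketone and is captured by its enolate oxygen; this closes ring C with the exocyclic C5=C6 bond, and the C8–OH lies trans and cannot compete.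

Step 7
Reactants: 15 γ-methylidene butenolide triol
Product: 17 (1R,4R,6R,8S,10R)-1,4-epoxy-8,10,13-trihydroxy-1,6-cyclogermacr-7(11)-en-12,6-olide (saturated 7-oxanorbornane ring A fused at C1–C6 to cyclohexane ring B, butenolide ring C on C6/C7), via oxanorbornene cycloadduct 16 (not isolated)
Conditions: H2O/EtOH 9:1 (0.02 M), BHT, 65 °C, 36 h; concentrate; RhCl(PPh3)3 (5 mol %), H2 (4 bar), EtOH/PhH, rt
Reagents that add atoms: none
Why: This is an intramolecular Diels–Alder reaction of furan, helped by the quaternary C10 next to the diene and by water; the four-atom tether reacts exo through a chair with both hydroxyls equatorial and the C10 methyl axial, which fixes C4 as R (and C1, C6), and hydrogenation of the strained C2=C3 bond blocks cycloreversion without touching the tetrasubstituted C7=C11 bond.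

Step 8
Reactants: 17 saturated tetracyclic lactone
Product: 20 (1S,4R,8S,10R)-1,4-epoxy-6,8,10,13-tetrahydroxygermacr-7(11)-en-12,6-olide (C6 epimers), via tetrabutylammonium hydroxy-carboxylate 18 (not isolated), via ring-expanded keto-carboxylate 19 (not isolated)
Conditions: Bu4NOH (1.0 equiv), THF/H2O, 0 °C, azeotropic drying (PhMe, ≤25 °C); [Ir(dF(CF3)ppy)2(5,5'-d(CF3)bpy)]PF6 (2 mol %), 2,4,6-triisopropylbenzenethiol (50 mol %), PhCF3/MeCN 4:1 (0.02 M), 450 nm LED, 25 °C; then 1 M HCl (1.0 equiv), 0 °C
Reagents that add atoms: tetrabutylammonium hydroxide CCCC[N+](CCCC)(CCCC)CCCC.[OH-] (oxygen in 20, cation in 18 and 19)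
Why: Proposed new method: opening the lactone places a carboxylate cis to, and hydrogen-bonded with, only the C6–OH, so the excited iridium photocatalyst can remove that O–H by concerted proton-coupled electron transfer (effective bond strength of the oxidant/carboxylate pair about 113 kcal/mol against about 105 for O–H); the C6 alkoxy radical then cleaves the congested C1–C6 bond, because this releases the oxanorbornane strain and gives a tertiary α-oxy radical while the alternatives would give a vinyl (C7) or primary (C5) radical; the thiol delivers H to C1 from the outer face, since the inner lobe is covered by the six-atom bridge, which gives the cis-2,5-THF with C1 = S; thiyl/thiolate turnover closes a redox-neutral cycle and acidification closes the keto acid to lactol 20. The closest known reaction types are photocatalytic PCET β-scission of unstrained cyclic alcohols with an external phosphate or collidine base plus a thiol, and Suárez alkoxy-radical fragmentation of β-alkoxy alcohols; the new features are the substrate-embedded base and the expansion of a 7-oxanorbornanol into an oxa-bridged ten-membered ring.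

Step 9
Reactants: 20 lactol tetraol; 21 acetyl chloride
Product: 22 13-O-acetyl derivative of 20
Conditions: AcCl (1.05 equiv), 2,4,6-collidine (2 equiv), CH2Cl2, −78 °C
Reagents that add atoms: none
Why: Acyl chloride with collidine at low temperature acylates only the primary C13–OH in the presence of the secondary, tertiary and lactol hydroxyls, and no stereocentre is affected.

Step 10
Reactants: 22 13-O-acetate; 23 methacryloyl chloride
Product: 25 (1S,4R,5E,8S,10R)-13-acetoxy-1,4-epoxy-10-hydroxy-8-methacryloyloxygermacra-5,7(11)-dien-12,6-olide (CNP0516045.1), via 6,8-bis-methacrylate 24 (not isolated)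
Conditions: 23 (2.5 equiv), Et3N (4 equiv), DMAP (10 mol %), BHT, CH2Cl2, −20 °C to rt
Reagents that add atoms: none
Why: DMAP-catalysed acylation esterifies the C8–OH and the lactol OH but not the hindered tertiary C10–OH; pseudo-ester 24 then ionises to the 2-oxofuranium ion and loses H5 (E1-type elimination), and the ten-membered ring allows only the ring-cis, that is 5E, ylidene lactone.

## Compound list
1 | 2-methylfuran | Cc1ccco1 | starting material
2 | acetic anhydride | CC(=O)OC(C)=O | starting material
3 | 1-(5-methylfuran-2-yl)ethan-1-one | CC(=O)c1ccc(C)o1 | intermediate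
4 | allylmagnesium bromide | C=CC[Mg]Br | starting material
5 | allyl(diisopropoxy)borane | C=CCB(OC(C)C)OC(C)C | intermediate
6 | (R)-2-(5-methylfuran-2-yl)pent-4-en-2-ol | C=CC[C@@](C)(O)c1ccc(C)o1 | intermediate
7 | (R)-3-hydroxy-3-(5-methylfuran-2-yl)butanal | O=CC[C@@](C)(O)c1ccc(C)o1 | intermediate
8 | prop-2-yn-1-ol | C#CCO | starting material
9 | N-methoxy-N-methylacetamide | CON(C)C(C)=O | starting material
10 | dilithiated propargyl alcohol | [Li]C#CCO[Li] | intermediate
11 | 5-hydroxypent-3-yn-2-one | CC(=O)C#CCO | intermediate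
12 | magnesium β-iodoallenolate of 11 | CC(O[Mg]I)=C=C(I)CO | intermediate
13 | (Z)-3-[(1S,3R)-1,3-dihydroxy-3-(5-methylfuran-2-yl)butyl]-5-hydroxy-4-iodopent-3-en-2-one | CC(=O)/C([C@@H](O)C[C@@](C)(O)c1ccc(C)o1)=C(\I)CO | intermediate
14 | carbon monoxide | [C-]#[O+] | starting material
15 | 4-[(1S,3R)-1,3-dihydroxy-3-(5-methylfuran-2-yl)butyl]-3-(hydroxymethyl)-5-methylidenefuran-2(5H)-one | C=C1OC(=O)C(CO)=C1[C@@H](O)C[C@@](C)(O)c1ccc(C)o1 | intermediate
16 | oxanorbornene cycloadduct (2,3-didehydro-17, same configuration) | C[C@]12C=C[C@@]3(O1)[C@](C)(O)C[C@H](O)C4=C(CO)C(=O)O[C@@]34C2 | intermediate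
17 | (1R,4R,6R,8S,10R) saturated tetracyclic epoxy-lactone triol | C[C@]12CC[C@@]3(O1)[C@](C)(O)C[C@H](O)C4=C(CO)C(=O)O[C@@]34C2 | intermediate
18 | tetrabutylammonium salt of the ring-C-opened (Z)-hydroxy acid | C[C@]12CC[C@@]3(O1)[C@](C)(O)C[C@H](O)/C(=C(\CO)C(=O)[O-])[C@]3(O)C2.CCCC[N+](CCCC)(CCCC)CCCC | intermediate
19 | tetrabutylammonium salt of the ring-expanded 6-keto-12-carboxylate | O[C@H]1C[C@@](C)(O)[C@@H]2CC[C@](C)(CC(=O)/C1=C(/CO)C(=O)[O-])O2.CCCC[N+](CCCC)(CCCC)CCCC | intermediate
20 | (1S,4R,8S,10R)-1,4-epoxy-6,8,10,13-tetrahydroxygermacr-7(11)-en-12,6-olide (C6 epimers) | O[C@H]1C[C@@](C)(O)[C@@H]2CC[C@](C)(CC3(O)OC(=O)C(CO)=C31)O2 | intermediate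
21 | acetyl chloride | CC(=O)Cl | starting material
22 | 13-O-acetyl-20 | O[C@H]1C[C@@](C)(O)[C@@H]2CC[C@](C)(CC3(O)OC(=O)C(COC(C)=O)=C31)O2 | intermediate
23 | methacryloyl chloride | C=C(C)C(=O)Cl | starting material
24 | 13-O-acetyl-6,8-di-O-methacryloyl-20 | C=C(C)C(=O)O[C@H]1C[C@@](C)(O)[C@@H]2CC[C@](C)(CC3(OC(=O)C(C)=C)OC(=O)C(COC(C)=O)=C31)O2 | intermediate
25 | CNP0516045.1 | C=C(C)C(=O)O[C@H]1C[C@@](C)(O)[C@@H]2CC[C@](C)(/C=C3/OC(=O)C(COC(C)=O)=C31)O2 | target

## Step count and risks
Total steps: 10. Longest linear sequence: 9 (steps 1, 2, 3, 5, 6, 7, 8, 9, 10; step 4 is a one-step branch).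

**Risk 1 – step 8 (the proposed new ring expansion).** The possible failures are these:
- unproductive PCET at the C13–OH;
- transannular addition of the C1 radical to the C7=C11 acceptor, which is why the thiol loading is high;
- later cleavage next to the C10–OH.

The fallback uses known chemistry, sets out from 17 and comes back at 20.
- Basha-type aminolysis with Me2AlNMe2 opens ring C to the stable (Z)-γ-hydroxy dimethylamide F1.
- Ac2O/pyridine acetylates only the C8 and C13 hydroxyls to give the diacetate F2.
- Suárez hypoiodite fragmentation (PhI(OAc)2, 1.1 equiv, I2, visible light) cleaves C1–C6. The α-oxy radical is oxidised, and the oxocarbenium ion is captured by acetate, which gives the ring-expanded C1-acetoxy ketal F3.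
- Ionic reduction with Et3SiH/BF3·OEt2 at −78 °C delivers hydride from the outer face and gives the cis-THF keto amide F4.
- LiOH, then dilute HCl in THF, removes the acetates and hydrolyses the amide with help from the neighbouring C6 ketone, which gives 20.

**Risk 2 – step 7 (IMDAF).** Three contiguous fully substituted carbons (C10, C1, C6) may make the equilibrium unfavourable. The fallback is temporary LUMO lowering by a redox relay. It sets out from 15 and comes back at 17.
- MnO2 oxidises the primary allylic C13–OH to the 3-formyl butenolide F5. Its extended acceptor, optionally activated as an iminium ion by a secondary amine salt, cyclises at room temperature.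
- Diimide reduction of the strained alkene gives the formyl tetracycle F6.
- NaBH4/CeCl3 returns 17.

**Risk 3 – step 5 (C8 configuration and alkene geometry in the halo-aldol).** The fallback sets C8 by catalyst control and builds ring C differently. It sets out from 7 and comes back at 15.
- TMSOTf/2,6-lutidine gives the silyl ether aldehyde F7.
- Me2Zn with the ProPhenol enantiomer that delivers the 8S carbinol adds methyl propiolate. A citric acid/MeOH work-up removes the silyl group and gives the γ-hydroxy ynoate F8.
- MgI2/paraformaldehyde halo-aldol (no new stereocentre, electrophile anti to iodine) gives the (Z)-β-iodo-α-(hydroxymethyl)acrylate F9.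
- LiOH gives the acid F10.
- Tandem cross-coupling and 5-exo-dig lactonisation with acetylene (Pd(PPh3)4, CuI, Et3N) gives 15.

## Further compounds
F1 | step 8 | ring-C-opened (Z)-γ-hydroxy N,N-dimethylamide of 17 | C[C@]12CC[C@@]3(O1)[C@](C)(O)C[C@H](O)/C(=C(\CO)C(=O)N(C)C)[C@]3(O)C2
F2 | step 8 | 8,13-di-O-acetyl-F1 | C[C@]12CC[C@@]3(O1)[C@](C)(O)C[C@H](OC(C)=O)/C(=C(\COC(C)=O)C(=O)N(C)C)[C@]3(O)C2
F3 | step 8 | ring-expanded 1-acetoxy-1,4-epoxy 6-keto amide (C1 epimers) | CC(=O)O[C@H]1C[C@@](C)(O)C2(OC(C)=O)CC[C@](C)(CC(=O)/C1=C(/COC(C)=O)C(=O)N(C)C)O2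
F4 | step 8 | (1S)-1,4-epoxy 6-keto amide diacetate | CC(=O)O[C@H]1C[C@@](C)(O)[C@@H]2CC[C@](C)(CC(=O)/C1=C(/COC(C)=O)C(=O)N(C)C)O2
F5 | step 7 | 3-formyl analogue of 15 | C=C1OC(=O)C(C=O)=C1[C@@H](O)C[C@@](C)(O)c1ccc(C)o1
F6 | step 7 | 13-oxo (formyl) analogue of 17 | C[C@]12CC[C@@]3(O1)[C@](C)(O)C[C@H](O)C4=C(C=O)C(=O)O[C@@]34C2
F7 | step 5 | (R)-3-(5-methylfuran-2-yl)-3-(trimethylsilyloxy)butanal | O=CC[C@@](C)(O[Si](C)(C)C)c1ccc(C)o1
F8 | step 5 | methyl (4S,6R)-4,6-dihydroxy-6-(5-methylfuran-2-yl)hept-2-ynoate | COC(=O)C#C[C@@H](O)C[C@@](C)(O)c1ccc(C)o1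
F9 | step 5 | methyl (Z,4S,6R)-4,6-dihydroxy-2-(hydroxymethyl)-3-iodo-6-(5-methylfuran-2-yl)hept-2-enoate | COC(=O)/C(CO)=C(\I)[C@@H](O)C[C@@](C)(O)c1ccc(C)o1
F10 | step 5 | carboxylic acid of F9 | OC(=O)/C(CO)=C(\I)[C@@H](O)C[C@@](C)(O)c1ccc(C)o1
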